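**Retrosynthetic overview**
1. The strategy rests on the cyclohexane C5–C10: quaternary C10 (vinyl C1=C2 and oxygenated C14) lies next to the C5 methine that carries the 2‑propenyl unit C4(=C3)–C15. This is the γ,δ‑unsaturated acid pattern of an Ireland–Claisen shift across C5–C10, so the ring is made by contraction of a ten‑membered α‑ethylidene lactone (ring C14(=O)–O–C3–C4=C5–C6–C7–C8–C9–C10).
2. The lactone is built with a Z C4=C5 olefin and with O6 tied to C12 as a trans‑fused cyclic methyl acetal. With the Z olefin both ketene acetal geometries (boat or chair array) put C14 cis to the C5 side chain, and allylic strain at C6 directs the new bond anti to O6.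
3. The lactone comes from macrolactonization of a C3‑hydroxy C14‑acid, then aldol condensation with acetaldehyde (C1, C2). C5–C6 is made by Felkin addition of a (Z)‑alkenylmagnesium (from propargyl alcohol) to a C6 aldehyde, and C7–C8 by an Evans syn‑aldol of a 4,4‑dimethoxybutanoyl imide with methyl 4‑oxobutanoate.
4. After the contraction: C14 acid to CH2OAc; acetal to lactol, α‑methylenation (C13) and oxidation to the lactone; allylic oxidation of C15 to the enal; O8 acylation with protected 2‑(hydroxymethyl)acrylic acid.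
5. Ring order: tetrahydrofuran acetal O6–C12 (later the γ‑lactone), then the ten‑membered lactone, then the cyclohexane in the key step.

Key step: step 14

Remark: atom numbers are those of the elemane skeleton (C1=C2 vinyl and C14 on C10; C3 and C15 on C4; C11, C12, C13 on C7; O6 and O8 on C6 and C8).
Remark on the chemistry: the acetal/lactol carbon C12 (compounds 19–34) is assumed to form as an anomer mixture that converges at lactone 35, so those SMILES carry no descriptor at C12; the ethylidene of 27 is drawn E, and either geometry gives the same dienolate.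

**Route**

Step 1
Reactants: 1 methyl 4,4-dimethoxybutanoate
Product: 2 lithium 4,4-dimethoxybutanoate
Conditions: LiOH·H2O (1.05 equiv), MeOH/H2O, rt; evaporate and dry
Reagents that add atoms: lithium hydroxide, [Li+].[OH-]
Why: Ester saponification; the salt is kept because the free acetal acid can lose methanol to a pseudo‑ester under acid.

Step 2
Reactants: 2 lithium 4,4-dimethoxybutanoate; 3 (R)-4-benzyloxazolidin-2-one
Product: 5 (R)-4-benzyl-3-(4,4-dimethoxybutanoyl)oxazolidin-2-one, via pivalic mixed anhydride 4 (not isolated)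
Conditions: PivCl, THF, −20 °C; then 3, Et3N (LiCl formed in situ), rt
Reagents that add atoms: none
Why: N‑acylation of the oxazolidinone through the mixed anhydride under LiCl/Et3N activation, with attack at the less hindered carbonyl.

Step 3
Reactants: 5 (R)-4-benzyl-3-(4,4-dimethoxybutanoyl)oxazolidin-2-one; 6 methyl 4-oxobutanoate
Product: 8 methyl (4S,5R)-6-[(R)-4-benzyl-2-oxooxazolidin-3-yl]-5-(2,2-dimethoxyethyl)-4-hydroxy-6-oxohexanoate, via boron enolate 7 (not isolated)
Conditions: n-Bu2BOTf, i-Pr2NEt, CH2Cl2, −78 → 0 °C; 6, −78 → 0 °C; pH 7 buffer, MeOH, 30% H2O2, 0 °C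
Reagents that add atoms: none
Why: Evans syn‑aldol in which the Z(O)‑boron enolate reacts through a Zimmerman–Traxler chair on the face away from the benzyl group, setting C7 (R) and C8 (S) syn; the adduct is silylated at once because a γ‑hydroxy ester can lactonize.

Step 4
Reactants: 8 aldol adduct
Product: 9 methyl (4S,5R)-6-[(R)-4-benzyl-2-oxooxazolidin-3-yl]-4-[(tert-butyldimethylsilyl)oxy]-5-(2,2-dimethoxyethyl)-6-oxohexanoate
Conditions: TBSOTf, 2,6-lutidine, CH2Cl2, −78 °C
Reagents that add atoms: tert-butyldimethylsilyl triflate, CC(C)(C)[Si](C)(C)OS(=O)(=O)C(F)(F)F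
Why: Silylation of the secondary aldol hydroxyl at −78 °C (where the dimethyl acetal should not ionize) blocks O8 and stops γ‑lactonization onto C14.

Step 5
Reactants: 9 silylated imide
Product: 10 methyl (4S,5S)-4-[(tert-butyldimethylsilyl)oxy]-5-(hydroxymethyl)-7,7-dimethoxyheptanoate
Conditions: NaBH4, THF/H2O (4:1), 0 °C → rt
Reagents that add atoms: none
Why: Borohydride reduces the activated N‑acyl oxazolidinone carbonyl to the C6 alcohol and releases the auxiliary, while the unactivated methyl ester is left.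

Step 6
Reactants: 10 primary alcohol
Product: 11 methyl (4S,5R)-4-[(tert-butyldimethylsilyl)oxy]-5-formyl-7,7-dimethoxyheptanoate
Conditions: Dess–Martin periodinane, NaHCO3, CH2Cl2, 0 °C → rt; used without storage
Reagents that add atoms: none
Why: Buffered Dess–Martin oxidation gives the α‑branched C6 aldehyde without epimerizing C7 or cleaving the acetal.

Step 7
Reactants: 12 propargyl alcohol
Product: 14 (Z)-3-iodo-2-methylprop-2-en-1-ol, via alkenylmagnesium alkoxide 13 (not isolated)
Conditions: MeMgBr (3 equiv), CuI (10 mol%), Et2O/THF, −10 °C → rt; then I2, −10 °C → rt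
Reagents that add atoms: methylmagnesium bromide, C[Mg]Br; iodine, II
Why: Copper‑catalysed anti‑carbomagnesiation of the propargylic alkoxide (magnesium chelated by the alkoxide) followed by iodinolysis with retention places CH2OH and iodine cis, which fixes the Z geometry of C4=C5 and installs C15.

Step 8
Reactants: 14 (Z)-3-iodo-2-methylprop-2-en-1-ol
Product: 15 (Z)-tert-butyl[(3-iodo-2-methylprop-2-en-1-yl)oxy]dimethylsilane
Conditions: TBSCl, imidazole, CH2Cl2, rt
Reagents that add atoms: tert-butyldimethylsilyl chloride, CC(C)(C)[Si](C)(C)Cl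
Why: Standard silylation of the primary allylic alcohol so that the iodide can be metalated.

Step 9
Reactants: 15 (Z)-alkenyl iodide; 11 C6 aldehyde
Product: 18 methyl (4S,5S,6R,7Z)-4,9-bis[(tert-butyldimethylsilyl)oxy]-5-(2,2-dimethoxyethyl)-6-hydroxy-8-methylnon-7-enoate, via alkenyllithium 16 (not isolated), via alkenylmagnesium bromide 17 (not isolated)
Conditions: t-BuLi (2 equiv), Et2O, −78 °C; MgBr2·OEt2; then 11, −78 °C; aq. NH4Cl
Reagents that add atoms: none
Why: Iodine–lithium exchange with retention, transmetalation to magnesium and Felkin–Anh addition (attack anti to C8, past the C7 hydrogen) form C5–C6 and should set C6 (R, 6,7‑syn); at −78 °C the aldehyde reacts far faster than the methyl ester.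

Step 10
Reactants: 18 allylic alcohol
Product: 19 methyl (4S)-4-[(tert-butyldimethylsilyl)oxy]-4-{(2R,3S)-2-[(Z)-3-hydroxy-2-methylprop-1-enyl]-5-methoxytetrahydrofuran-3-yl}butanoate
Conditions: CSA (10 mol%), MeOH/CH2Cl2, 0 °C
Reagents that add atoms: none
Why: Acid‑catalysed methanolysis removes the primary allylic silyl ether while the C6 hydroxyl closes onto C12 to the five‑membered cyclic methyl acetal (trans‑2,3‑disubstituted), masking O6 and C12 in one ring; the hindered secondary C8 silyl ether should survive.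

Step 11
Reactants: 19 hydroxy ester
Product: 20 (4S)-4-[(tert-butyldimethylsilyl)oxy]-4-{(2R,3S)-2-[(Z)-3-hydroxy-2-methylprop-1-enyl]-5-methoxytetrahydrofuran-3-yl}butanoic acid
Conditions: LiOH, THF/MeOH/H2O, rt; 1 M HCl to pH 4–5 at 0 °C, extract at once
Reagents that add atoms: lithium hydroxide, [Li+].[OH-]
Why: Saponification of the unhindered methyl ester; silyl ether and acetal are stable to base.

Step 12
Reactants: 20 seco acid
Product: 22 ten-membered lactone (6R,7S,8S; C4=C5 Z; C14 acyl on O–C3; C8 OTBS; trans-fused 12-methoxytetrahydrofuran O6–C12), via nitrobenzoic mixed anhydride 21 (not isolated)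
Conditions: 2-methyl-6-nitrobenzoic anhydride (MNBA), DMAP, CH2Cl2 (about 1 mM), rt, slow addition of 20
Reagents that add atoms: none
Why: Shiina macrolactonization (mixed anhydride, DMAP acyl transfer) under high dilution; the Z olefin and the trans‑fused acetal ring act as turn elements for closing the ten‑membered ring.

Step 13
Reactants: 22 ten-membered lactone; 23 acetaldehyde
Product: 27 α-ethylidene ten-membered lactone (as 22 with C10=C1H–C2H3 and E geometry), via lithium enolate 24 (not isolated), via lithium aldolate 25 (not isolated), via mesylate 26 (not isolated)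
Conditions: LDA, THF, −78 °C; 23, −78 °C; MsCl, −78 → 0 °C; DBU, 0 °C → rt
Reagents that add atoms: none
Why: Lithium enolate aldol, mesylation of the aldolate and E1cB elimination (aldol condensation) install C1 and C2 as the ethylidene group; enolate rearrangement is slow at −78 °C and the transient stereocentres are destroyed.

Step 14
Reactants: 27 α-ethylidene ten-membered lactone
Product: 30 (5S,6R,7S,8S,10R)-8-[(tert-butyldimethylsilyl)oxy]-12-methoxy-6,12-epoxyelema-1,3-dien-14-oic acid, via trimethylsilyl ketene acetal 28 (not isolated), via trimethylsilyl ester 29 (not isolated)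
Conditions: LDA, TMSCl/Et3N (internal quench), THF/DMPU, −78 °C → rt; PhMe, 80 °C; then H2O/THF, pH 5
Reagents that add atoms: none
Why: LDA removes a γ‑hydrogen from the C2 methyl of the ethylidene unit and chlorotrimethylsilane traps the cross‑conjugated dienolate on oxygen as ketene acetal 28 (C2=C1–C10=C14(OSiMe3)–O–C3), whose C10=C14–O–C3–C4=C5 segment is an allyl vinyl ether held inside the ring; a concerted suprafacial [3,3] shift forms C5–C10 and breaks O–C3, giving silyl ester 29 and, on hydrolysis, acid 30 with the C1=C2 vinyl and C4(=C3)–C15 isopropenyl groups. The closest known reactions are the alicyclic Ireland–Claisen ring contraction of unsaturated macrolactones and the Ireland–Claisen rearrangement of allyl ester dienolates made by deconjugative γ‑enolization. The cyclohexane C5–C10 closes transannularly by four‑atom contraction of the ten‑membered ring: with the Z olefin the cis in‑ring ketene acetal can only reach a boat six‑centre array and the trans one only a chair. Both arrays place C14 and C4 on the same face, so the cis relation of the C10 carboxyl and the C5 isopropenyl group (C10 R, vinyl α) follows from the Z geometry of C4=C5 whatever the ketene acetal geometry. The face is set by C6: allylic 1,3‑strain with the cis C3 methylene keeps H6 in the olefin plane, so C10 bonds to C5 anti to O6 (C5 S), with the trans‑fused acetal ring and the C8 silyloxy group pseudo‑equatorial on the forming ring. The step needs γ‑deprotonation and O‑silylation to outrun conjugate addition of the amide and fragmentation of the enolate to a ketene, which DMPU and the internal silyl chloride quench at −78 °C are meant to secure; there is only one allyl vinyl ether unit, so no regiochemical alternative exists.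

Step 15
Reactants: 30 ring-contracted acid
Product: 31 (5S,6R,7S,8S,10R)-8-[(tert-butyldimethylsilyl)oxy]-12-methoxy-6,12-epoxyelema-1,3-dien-14-ol
Conditions: LiAlH4, THF, 0 → 45 °C; Fieser work-up
Reagents that add atoms: none
Why: LiAlH4 reduces the hindered acid to the neopentyl C14 alcohol; silyl ether, acetal and olefins are inert.

Step 16
Reactants: 31 C14 alcohol
Product: 32 (5S,6R,7S,8S,10R)-8-[(tert-butyldimethylsilyl)oxy]-12-methoxy-6,12-epoxyelema-1,3-dien-14-yl acetate
Conditions: Ac2O, pyridine, DMAP (cat.), CH2Cl2, rt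
Reagents that add atoms: acetic anhydride, CC(=O)OC(C)=O
Why: Acylation of the primary alcohol installs the C14 acetate of the target before any base‑sensitive group is present.

Step 17
Reactants: 32 acetate
Product: 33 14-acetoxy-8α-[(tert-butyldimethylsilyl)oxy]-6α,12-epoxyelema-1,3-dien-12-ol (lactol; 5S,6R,7S,8S,10R)
Conditions: AcOH/THF/H2O (3:1:1), 40 °C
Reagents that add atoms: water, O
Why: Mild aqueous acid hydrolyses the tetrahydrofuranyl methyl acetal (THP‑like lability) to the lactol without touching the secondary silyl ether or the acetate; O8 stays protected so that only O6 can hold C12.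

Step 18
Reactants: 33 lactol
Product: 34 14-acetoxy-8α-[(tert-butyldimethylsilyl)oxy]-6α,12-epoxyelema-1,3,11(13)-trien-12-ol (α-methylene lactol; 5S,6R,7S,8S,10R)
Conditions: 37% aq. HCHO, pyrrolidine (20 mol%), propionic acid (20 mol%), i-PrOH, 45 °C
Reagents that add atoms: formaldehyde, C=O
Why: Amine‑catalysed Mannich α‑methylenation of aldehydes, acting on the ring‑opened hydroxy‑aldehyde tautomer of the lactol (enamine plus formaldehyde‑derived iminium, then β‑elimination), adds C13; the product recloses to the lactol and the mild conditions tolerate the acetate.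

Step 19
Reactants: 34 α-methylene lactol
Product: 35 14-acetoxy-8α-[(tert-butyldimethylsilyl)oxy]elema-1,3,11(13)-trien-12,6α-olide (5S,6R,7S,8S,10R)
Conditions: activated MnO2, CH2Cl2, rt
Reagents that add atoms: none
Why: Manganese dioxide oxidation of the allylic lactol gives the α‑methylene‑γ‑lactone, trans‑fused at C6–C7.

Step 20
Reactants: 35 α-methylene lactone
Product: 36 14-acetoxy-8α-[(tert-butyldimethylsilyl)oxy]-15-hydroxyelema-1,3,11(13)-trien-12,6α-olide (5S,6R,7S,8S,10R)
Conditions: SeO2 (0.5 equiv), t-BuOOH (anhydrous), CH2Cl2, rt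
Reagents that add atoms: tert-butyl hydroperoxide, CC(C)(C)OO (oxygen delivered through catalytic selenium dioxide, O=[Se]=O)
Why: Selenium dioxide allylic oxidation (ene reaction, then [2,3] shift) of the only electron‑rich 1,1‑disubstituted olefin with an allylic methyl; the vinyl group has no allylic hydrogen and the α‑methylene lactone is electron‑poor.

Step 21
Reactants: 36 allylic alcohol (with any enal already formed)
Product: 37 14-acetoxy-8α-[(tert-butyldimethylsilyl)oxy]-15-oxoelema-1,3,11(13)-trien-12,6α-olide (5R,6R,7S,8S,10R)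
Conditions: activated MnO2, CH2Cl2, rt
Reagents that add atoms: none
Why: Selective oxidation of the primary allylic alcohol to the α‑substituted acrolein.

Step 22
Reactants: 37 enal
Product: 38 14-acetoxy-8α-hydroxy-15-oxoelema-1,3,11(13)-trien-12,6α-olide (5R,6R,7R,8S,10R)
Conditions: HF·pyridine, THF, 0 °C → rt
Reagents that add atoms: none
Why: Acidic fluoride cleaves the secondary silyl ether; enal, α‑methylene lactone and acetate are stable to these conditions.

Step 23
Reactants: 39 ethyl 2-(hydroxymethyl)acrylate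
Product: 40 ethyl 2-{[(tert-butyldimethylsilyl)oxy]methyl}acrylate
Conditions: TBSCl, imidazole, CH2Cl2, 0 °C → rt
Reagents that add atoms: tert-butyldimethylsilyl chloride, CC(C)(C)[Si](C)(C)Cl
Why: Silylation of the primary alcohol so that the acid can later be activated without self‑esterification.

Step 24
Reactants: 40 silylated ester
Product: 41 2-{[(tert-butyldimethylsilyl)oxy]methyl}acrylic acid
Conditions: LiOH, THF/H2O, 0 °C → rt; dilute HCl to pH 4
Reagents that add atoms: lithium hydroxide, [Li+].[OH-]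
Why: Saponification of the ethyl ester under conditions that leave the silyl ether and the acrylate double bond intact.

Step 25
Reactants: 38 C8 alcohol; 41 2-{[(tert-butyldimethylsilyl)oxy]methyl}acrylic acid
Product: 43 14-acetoxy-8α-(2-{[(tert-butyldimethylsilyl)oxy]methyl}acryloyloxy)-15-oxoelema-1,3,11(13)-trien-12,6α-olide, via trichlorobenzoic mixed anhydride 42 (not isolated)
Conditions: 2,4,6-trichlorobenzoyl chloride, Et3N, PhMe, rt; then 38, DMAP, rt
Reagents that add atoms: none
Why: Yamaguchi esterification of the equatorial secondary C8 alcohol through the mixed anhydride and DMAP acyl transfer.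

Step 26
Reactants: 43 silyl-protected ester
Product: 44 target, 14-acetoxy-8α-[2-(hydroxymethyl)acryloyloxy]-15-oxoelema-1,3,11(13)-trien-12,6α-olide (5R,6R,7R,8S,10R)
Conditions: HF·pyridine, pyridine/THF, 0 °C
Reagents that add atoms: none
Why: Mild fluoride cleavage of the primary allylic silyl ether releases the hydroxymethyl group without affecting the enal, the two acrylate‑type esters or the acetate.

**Compound list**
1 | methyl 4,4-dimethoxybutanoate | COC(=O)CCC(OC)OC | starting material
2 | lithium 4,4-dimethoxybutanoate | [Li+].[O-]C(=O)CCC(OC)OC | intermediate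
3 | (R)-4-benzyloxazolidin-2-one | O=C1N[C@H](Cc2ccccc2)CO1 | starting material
4 | 4,4-dimethoxybutanoic pivalic anhydride (not isolated) | COC(OC)CCC(=O)OC(=O)C(C)(C)C | intermediate
5 | (R)-4-benzyl-3-(4,4-dimethoxybutanoyl)oxazolidin-2-one | COC(OC)CCC(=O)N1C(=O)OC[C@H]1Cc1ccccc1 | intermediate
6 | methyl 4-oxobutanoate | COC(=O)CCC=O | starting material
7 | (Z)-di-n-butylboron enolate of 5 (not isolated) | CCCCB(CCCC)O/C(=C\CC(OC)OC)N1C(=O)OC[C@H]1Cc1ccccc1 | intermediate
8 | methyl (4S,5R)-6-[(R)-4-benzyl-2-oxooxazolidin-3-yl]-5-(2,2-dimethoxyethyl)-4-hydroxy-6-oxohexanoate (C7 R, C8 S) | COC(=O)CC[C@H](O)[C@@H](CC(OC)OC)C(=O)N1C(=O)OC[C@H]1Cc1ccccc1 | intermediate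
9 | 4-O-TBS ether of 8 | COC(=O)CC[C@H](O[Si](C)(C)C(C)(C)C)[C@@H](CC(OC)OC)C(=O)N1C(=O)OC[C@H]1Cc1ccccc1 | intermediate
10 | methyl (4S,5S)-4-[(tert-butyldimethylsilyl)oxy]-5-(hydroxymethyl)-7,7-dimethoxyheptanoate | COC(=O)CC[C@H](O[Si](C)(C)C(C)(C)C)[C@@H](CC(OC)OC)CO | intermediate
11 | methyl (4S,5R)-4-[(tert-butyldimethylsilyl)oxy]-5-formyl-7,7-dimethoxyheptanoate | COC(=O)CC[C@H](O[Si](C)(C)C(C)(C)C)[C@@H](CC(OC)OC)C=O | intermediate
12 | propargyl alcohol | C#CCO | starting material
13 | (Z)-[3-(bromomagnesiooxy)-2-methylprop-1-enyl]magnesium bromide (not isolated) | Br[Mg]OC/C(C)=C\[Mg]Br | intermediate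
14 | (Z)-3-iodo-2-methylprop-2-en-1-ol | OC/C(C)=C\I | intermediate
15 | (Z)-tert-butyl[(3-iodo-2-methylprop-2-en-1-yl)oxy]dimethylsilane | CC(C)(C)[Si](C)(C)OC/C(C)=C\I | intermediate
16 | (Z)-alkenyllithium from 15 (not isolated) | CC(C)(C)[Si](C)(C)OC/C(C)=C\[Li] | intermediate
17 | (Z)-alkenylmagnesium bromide from 15 (not isolated) | CC(C)(C)[Si](C)(C)OC/C(C)=C\[Mg]Br | intermediate
18 | methyl (4S,5S,6R,7Z)-4,9-bis[(tert-butyldimethylsilyl)oxy]-5-(2,2-dimethoxyethyl)-6-hydroxy-8-methylnon-7-enoate (C6 R, C7 S, C8 S) | CC(C)(C)[Si](C)(C)OC/C(C)=C\[C@@H](O)[C@H](CC(OC)OC)[C@@H](O[Si](C)(C)C(C)(C)C)CCC(=O)OC | intermediate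
19 | methyl (4S)-4-[(tert-butyldimethylsilyl)oxy]-4-{(2R,3S)-2-[(Z)-3-hydroxy-2-methylprop-1-enyl]-5-methoxytetrahydrofuran-3-yl}butanoate (C12 anomers) | COC(=O)CC[C@H](O[Si](C)(C)C(C)(C)C)[C@H]1CC(OC)O[C@@H]1/C=C(/C)CO | intermediate
20 | (4S)-4-[(tert-butyldimethylsilyl)oxy]-4-{(2R,3S)-2-[(Z)-3-hydroxy-2-methylprop-1-enyl]-5-methoxytetrahydrofuran-3-yl}butanoic acid | OC(=O)CC[C@H](O[Si](C)(C)C(C)(C)C)[C@H]1CC(OC)O[C@@H]1/C=C(/C)CO | intermediate
21 | mixed anhydride of 20 with 2-methyl-6-nitrobenzoic acid (not isolated) | Cc1cccc([N+](=O)[O-])c1C(=O)OC(=O)CC[C@H](O[Si](C)(C)C(C)(C)C)[C@H]1CC(OC)O[C@@H]1/C=C(/C)CO | intermediate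
22 | ten-membered lactone (6R,7S,8S; ring C14(=O)–O–C3–C4(Me)=C5–C6–C7–C8–C9–C10, C4=C5 Z, C8 OTBS, trans-fused 12-methoxytetrahydrofuran O6–C12–C11) | O=C1CC[C@H](O[Si](C)(C)C(C)(C)C)[C@H]2CC(OC)O[C@@H]2/C=C(/C)CO1 | intermediate
23 | acetaldehyde | CC=O | starting material
24 | lithium enolate of 22 (not isolated) | [Li]OC1=CC[C@H](O[Si](C)(C)C(C)(C)C)[C@H]2CC(OC)O[C@@H]2/C=C(/C)CO1 | intermediate
25 | lithium aldolate, 10-(1-lithiooxyethyl) lactone (not isolated, diastereomer mixture) | CC(O[Li])C1C[C@H](O[Si](C)(C)C(C)(C)C)[C@H]2CC(OC)O[C@@H]2/C=C(/C)COC1=O | intermediate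
26 | mesylate, 10-(1-mesyloxyethyl) lactone (not isolated) | CC(OS(C)(=O)=O)C1C[C@H](O[Si](C)(C)C(C)(C)C)[C@H]2CC(OC)O[C@@H]2/C=C(/C)COC1=O | intermediate
27 | α-ethylidene ten-membered lactone (22 with C10=C1H–C2H3, E; 6R,7S,8S) | O=C1/C(=C/C)C[C@H](O[Si](C)(C)C(C)(C)C)[C@H]2CC(OC)O[C@@H]2/C=C(/C)CO1 | intermediate (key-step precursor)
28 | trimethylsilyl ketene acetal of 27, C2=C1–C10=C14(OSiMe3)–O–C3 (not isolated) | C=CC1=C(O[Si](C)(C)C)OC/C(C)=C\[C@H]2OC(OC)C[C@@H]2[C@@H](O[Si](C)(C)C(C)(C)C)C1 | intermediate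
29 | trimethylsilyl ester of 30 (not isolated) | C=C[C@]1(C(=O)O[Si](C)(C)C)C[C@H](O[Si](C)(C)C(C)(C)C)[C@H]2CC(OC)O[C@@H]2[C@H]1C(C)=C | intermediate
30 | (5S,6R,7S,8S,10R)-8-[(tert-butyldimethylsilyl)oxy]-12-methoxy-6,12-epoxyelema-1,3-dien-14-oic acid (10β-CO2H, 10α-vinyl, 5β-isopropenyl, 6α-O, 8α-OTBS) | C=C[C@]1(C(=O)O)C[C@H](O[Si](C)(C)C(C)(C)C)[C@H]2CC(OC)O[C@@H]2[C@H]1C(C)=C | intermediate (key-step product)
31 | (5S,6R,7S,8S,10R)-8-[(tert-butyldimethylsilyl)oxy]-12-methoxy-6,12-epoxyelema-1,3-dien-14-ol | C=C[C@]1(CO)C[C@H](O[Si](C)(C)C(C)(C)C)[C@H]2CC(OC)O[C@@H]2[C@H]1C(C)=C | intermediate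
32 | 14-acetate of 31 | C=C[C@]1(COC(C)=O)C[C@H](O[Si](C)(C)C(C)(C)C)[C@H]2CC(OC)O[C@@H]2[C@H]1C(C)=C | intermediate
33 | 14-acetoxy-8α-[(tert-butyldimethylsilyl)oxy]-6α,12-epoxyelema-1,3-dien-12-ol (lactol) | C=C[C@]1(COC(C)=O)C[C@H](O[Si](C)(C)C(C)(C)C)[C@H]2CC(O)O[C@@H]2[C@H]1C(C)=C | intermediate
34 | 14-acetoxy-8α-[(tert-butyldimethylsilyl)oxy]-6α,12-epoxyelema-1,3,11(13)-trien-12-ol (α-methylene lactol) | C=C[C@]1(COC(C)=O)C[C@H](O[Si](C)(C)C(C)(C)C)[C@H]2C(=C)C(O)O[C@@H]2[C@H]1C(C)=C | intermediate
35 | 14-acetoxy-8α-[(tert-butyldimethylsilyl)oxy]elema-1,3,11(13)-trien-12,6α-olide (5S,6R,7S,8S,10R) | C=C[C@]1(COC(C)=O)C[C@H](O[Si](C)(C)C(C)(C)C)[C@H]2C(=C)C(=O)O[C@@H]2[C@H]1C(C)=C | intermediate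
36 | 14-acetoxy-8α-[(tert-butyldimethylsilyl)oxy]-15-hydroxyelema-1,3,11(13)-trien-12,6α-olide | C=C[C@]1(COC(C)=O)C[C@H](O[Si](C)(C)C(C)(C)C)[C@H]2C(=C)C(=O)O[C@@H]2[C@H]1C(=C)CO | intermediate
37 | 14-acetoxy-8α-[(tert-butyldimethylsilyl)oxy]-15-oxoelema-1,3,11(13)-trien-12,6α-olide (5R,6R,7S,8S,10R) | C=C[C@]1(COC(C)=O)C[C@H](O[Si](C)(C)C(C)(C)C)[C@H]2C(=C)C(=O)O[C@@H]2[C@H]1C(=C)C=O | intermediate
38 | 14-acetoxy-8α-hydroxy-15-oxoelema-1,3,11(13)-trien-12,6α-olide (5R,6R,7R,8S,10R) | C=C[C@]1(COC(C)=O)C[C@H](O)[C@H]2C(=C)C(=O)O[C@@H]2[C@H]1C(=C)C=O | intermediate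
39 | ethyl 2-(hydroxymethyl)acrylate | CCOC(=O)C(=C)CO | starting material
40 | ethyl 2-{[(tert-butyldimethylsilyl)oxy]methyl}acrylate | CCOC(=O)C(=C)CO[Si](C)(C)C(C)(C)C | intermediate
41 | 2-{[(tert-butyldimethylsilyl)oxy]methyl}acrylic acid | OC(=O)C(=C)CO[Si](C)(C)C(C)(C)C | intermediate
42 | mixed anhydride of 41 with 2,4,6-trichlorobenzoic acid (not isolated) | O=C(OC(=O)c1c(Cl)cc(Cl)cc1Cl)C(=C)CO[Si](C)(C)C(C)(C)C | intermediate
43 | 14-acetoxy-8α-(2-{[(tert-butyldimethylsilyl)oxy]methyl}acryloyloxy)-15-oxoelema-1,3,11(13)-trien-12,6α-olide | C=C[C@]1(COC(C)=O)C[C@H](OC(=O)C(=C)CO[Si](C)(C)C(C)(C)C)[C@H]2C(=C)C(=O)O[C@@H]2[C@H]1C(=C)C=O | intermediate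
44 | CNP0185525.1, 14-acetoxy-8α-[2-(hydroxymethyl)acryloyloxy]-15-oxoelema-1,3,11(13)-trien-12,6α-olide (5R,6R,7R,8S,10R) | C=C[C@]1(COC(C)=O)C[C@H](OC(=O)C(=C)CO)[C@H]2C(=C)C(=O)O[C@@H]2[C@H]1C(=C)C=O | target

**Step count and weak points**
Total: 26 steps. Longest linear sequence: 22 steps (steps 1–6, 9–22, 25, 26, from methyl 4,4-dimethoxybutanoate).

Steps most likely to fail:

1. Step 14 (key step). The amide may add in conjugate fashion instead of removing the γ‑hydrogen, the dienolate may fragment to a vinylketene and the C3 alkoxide before it is silylated, or the strained boat array may raise the barrier so that desilylation or hydrogen shifts compete; some leakage to the other face of C5 is also possible. The fallback separates ring contraction from construction of the quaternary centre and sets out from lactone 22. The simple lactone enolate is silylated (LDA, TMSCl/Et3N, THF, −78 °C → PhMe, 80 °C), and the alicyclic Ireland–Claisen contraction should give, after hydrolysis, the C10–H acid F1 (carboxyl β, cis to the isopropenyl group). Diazomethane‑type esterification (TMSCHN2, MeOH/PhMe) gives the methyl ester F2. Its enolate (LDA, −78 °C) is expected to take acetaldehyde from the equatorial direction, giving the β‑hydroxy ester F3 with the new carbon α. Syn‑elimination with Burgess reagent (PhMe, 70 °C), which can only run toward the methyl group, gives the vinyl ester F4. LiAlH4 reduction of F4 comes back to the route at alcohol 31.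

2. Step 12. Intermolecular acylation may outrun closure of the strained ten‑membered ring, giving the diolide and oligomers. The fallback sets out from seco acid 20 and closes the ring at the alkyl–oxygen bond instead of the acyl–oxygen bond: a Mitsunobu macrolactonization (PPh3, DIAD, PhMe, high dilution, slow addition), in which the carboxylate displaces the activated primary allylic C3 oxygen. It makes no new compound (F0) and comes back at lactone 22.

3. Step 9. Facial selectivity may be poor, because 1,3‑induction from the C8 silyloxy group opposes the Felkin preference, and the α‑branched aldehyde may partly epimerize under the basic reagent. The fallback recycles the wrong isomer by inversion. It sets out from the product mixture of step 9 (made from aldehyde 11 and iodide 15): the separated 6S alcohol, the C6 epimer F5, is esterified under Mitsunobu conditions (4‑nitrobenzoic acid, PPh3, DIAD, PhMe), where SN2' attack is blocked by the fully substituted C4, to give the inverted 4‑nitrobenzoate F6. Methanolysis (K2CO3, MeOH) comes back to the route at alcohol 18.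

Further compounds
F1 | step 14 | ring-contracted acid with H in place of the C10 vinyl group (10β-CO2H; otherwise as 30) | OC(=O)[C@H]1C[C@H](O[Si](C)(C)C(C)(C)C)[C@H]2CC(OC)O[C@@H]2[C@H]1C(C)=C
F2 | step 14 | methyl ester of F1 | COC(=O)[C@H]1C[C@H](O[Si](C)(C)C(C)(C)C)[C@H]2CC(OC)O[C@@H]2[C@H]1C(C)=C
F3 | step 14 | methyl ester with 10α-(1-hydroxyethyl) group (carbinol epimers) | COC(=O)[C@@]1(C(C)O)C[C@H](O[Si](C)(C)C(C)(C)C)[C@H]2CC(OC)O[C@@H]2[C@H]1C(C)=C
F4 | step 14 | methyl ester of acid 30 | COC(=O)[C@@]1(C=C)C[C@H](O[Si](C)(C)C(C)(C)C)[C@H]2CC(OC)O[C@@H]2[C@H]1C(C)=C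
F0 | step 12 | none | none
F5 | step 9 | C6 epimer of 18 (6S) | CC(C)(C)[Si](C)(C)OC/C(C)=C\[C@H](O)[C@H](CC(OC)OC)[C@@H](O[Si](C)(C)C(C)(C)C)CCC(=O)OC
F6 | step 9 | 6-O-(4-nitrobenzoate) of 18 (6R) | CC(C)(C)[Si](C)(C)OC/C(C)=C\[C@@H](OC(=O)c1ccc(cc1)[N+](=O)[O-])[C@H](CC(OC)OC)[C@@H](O[Si](C)(C)C(C)(C)C)CCC(=O)OC
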